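**Retrosynthetic overview**
- The (3R,4R)-lactone comes from its (4R)-precursor by epimerisation of C3 alone. C3 is alpha to the lactone carbonyl C2 and is the only enolisable centre, and the trans-3,4-dibenzyl arrangement is the more stable one.
- The (4R)-lactone comes from methyl 4-oxo-2,3-bis(3,4,5-trimethoxybenzyl)butanoate by forming C5-H and then O1-C2. The strategy rests on this feature of ring O1/C2(=O)/C3/C4/C5: C4 is alpha to C5, which is an aldehyde carbon before closure, so C4 is labile in the open chain, whereas C3 is labile only in the lactone. All four stereoisomers of the open-chain aldehyde ester can therefore be drained into one lactone.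
- The aldehyde ester comes from a C4-CH2Ar bond (enamine benzylation), the aldehyde from alkene cleavage, and the C3-allyl bond from ester enolate alkylation of methyl 3-(3,4,5-trimethoxyphenyl)propanoate.
- Ring order: both arene rings are bought; the lactone is the only ring made, and it closes in the key step.

Key step: step 5

Remark on numbering: lactone numbering (O1, C2, C3, C4, C5) is used for the open-chain compounds as well; C2, C3 and C4 of the butanoates are C3, C4 and C5 of the lactone.

Assumption: the sense of induction of RuCl2(xylBINAP)(DAIPEN) on an aldehyde with two alkyl branches cannot be taken over from alpha-aryl aldehydes. The route is written for the enantiomer of the complex that gives the (4R)-lactone, to be identified in a first run.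

**Route**

Step 1
Reactants: 1 3-(3,4,5-trimethoxyphenyl)propanoic acid
Product: 2 methyl 3-(3,4,5-trimethoxyphenyl)propanoate
Conditions: MeOH, H2SO4 (cat.), reflux
Reagents that add atoms: methanol, CO
Why: Fischer esterification, an acid-catalysed acyl substitution driven by the excess of methanol, with the aryl methyl ethers inert.

Step 2
Reactants: 2 methyl 3-(3,4,5-trimethoxyphenyl)propanoate; 3 allyl bromide
Product: 4 methyl 2-(3,4,5-trimethoxybenzyl)pent-4-enoate (racemic)
Conditions: LiN(iPr)2, THF, -78 °C; then 3, -78 °C to 25 °C
Reagents that add atoms: none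
Why: Ester enolate alkylation (SN2 on the allylic bromide) of the lithium enolate formed at low temperature; the new centre C3 is made racemic on purpose because it is equilibrated in the last step.

Step 3
Reactants: 4 methyl 2-(3,4,5-trimethoxybenzyl)pent-4-enoate
Product: 5 methyl 4-oxo-2-(3,4,5-trimethoxybenzyl)butanoate (racemic)
Conditions: OsO4 (2 mol %), NaIO4 (4 equiv), 2,6-lutidine, dioxane/H2O (3:1), 25 °C
Reagents that add atoms: sodium periodate, [Na+].[O-]I(=O)(=O)=O (terminal source of the aldehyde oxygen, passed on through osmium tetroxide, O=[Os](=O)(=O)=O)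
Why: Lemieux-Johnson oxidation, in which OsO4 dihydroxylates the terminal alkene and NaIO4 cleaves the diol and reoxidises osmium while 2,6-lutidine holds back over-oxidation; the ester and the electron-rich arene are not touched.

Step 4
Reactants: 5 methyl 4-oxo-2-(3,4,5-trimethoxybenzyl)butanoate; 6 3,4,5-trimethoxybenzyl chloride
Product: 9 methyl 4-oxo-2,3-bis(3,4,5-trimethoxybenzyl)butanoate (all four stereoisomers), via pyrrolidine enamine 7 (not isolated), via iminium chloride 8 (not isolated)
Conditions: pyrrolidine (1.1 equiv), 4 Å molecular sieves, toluene, 0 to 25 °C, then evaporation; 6 (1.0 equiv), MeCN, 80 °C; then H2O, 25 °C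
Reagents that add atoms: water, O
Why: Stork enamine alkylation, in which the enamine of the alpha-unbranched aldehyde attacks the benzylic chloride at carbon (benzylic N-alkylation being reversible at 80 °C) and water hydrolyses the iminium salt; C4 forms without any control, which is exactly what the next step requires.

Step 5
Reactants: 9 methyl 4-oxo-2,3-bis(3,4,5-trimethoxybenzyl)butanoate (all four stereoisomers)
Product: 11 (4R)-3,4-bis(3,4,5-trimethoxybenzyl)oxolan-2-one (C3 epimers), via hydroxy ester 10 (not isolated)
Conditions: RuCl2(xylBINAP)(DAIPEN) (1 mol %; matched ligand pair, the catalyst enantiomer being chosen to give 4R), KOtBu (20 mol %), H2 (5 atm), iPrOH, 25 °C; then AcOH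
Reagents that add atoms: none
Why: Proposed new method: KOtBu and H2 turn the dichloride into the RuH2(diphosphine)(diamine) complex of divalent ruthenium, which hands a hydride from Ru and a proton from the NH2 group to the aldehyde C=O of 9 through an outer-sphere six-membered transition state, while the same alkoxide epimerises C4 through the potassium enolate of the aldehyde faster than the disfavoured C4 epimer is reduced; the closest known reaction type is the hydrogenative dynamic kinetic resolution of alpha-aryl aldehydes with this catalyst family, and the untested element is an alpha carbon that carries two sp3 branches. The new stereocentre C4 is set as R by the catalyst, which must tell the CH2Ar branch from the larger, ester-bearing CH(CO2Me)CH2Ar branch in the chiral pocket of xylBINAP and DAIPEN, so that all four stereoisomers of 9 drain into the (4R)-alkoxide of 10. That alkoxide attacks the methyl ester carbonyl in a 5-exo-trig closure and expels methoxide, which forms the O1-C2 bond and the lactone ring and returns the base. The step needs three selectivities: discrimination of the C4 epimers in both C3 series, reduction of the aldehyde only, and enolisation that outpaces the slow reduction. The substrate secures the second and third, since the aldehyde is far more electrophilic than the ester or lactone carbonyl at 25 °C and its alpha C-H is the most acidic C-H in the molecule, and a low H2 pressure with a high base loading widens the margin; C3 is left unsettled on purpose, because in 11 it is the only enolisable centre and is dealt with in step 6.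

Step 6
Reactants: 11 (4R)-3,4-bis(3,4,5-trimethoxybenzyl)oxolan-2-one (C3 epimers)
Product: 12 (3R,4R)-3,4-bis(3,4,5-trimethoxybenzyl)oxolan-2-one, (-)-cubebininolide
Conditions: DBU (1 equiv), toluene, 110 °C
Reagents that add atoms: none
Why: Base-mediated epimerisation under thermodynamic control, in which DBU reversibly deprotonates C3 (alpha to C2=O; C4 is beta and cannot enolise) and reprotonation accumulates the trans lactone, so that C3 becomes R relative to the fixed 4R centre.

**Compound list**
1 | 3-(3,4,5-trimethoxyphenyl)propanoic acid | COc1cc(CCC(=O)O)cc(OC)c1OC | starting material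
2 | methyl 3-(3,4,5-trimethoxyphenyl)propanoate | COC(=O)CCc1cc(OC)c(OC)c(OC)c1 | intermediate
3 | allyl bromide (3-bromoprop-1-ene) | C=CCBr | starting material
4 | methyl 2-(3,4,5-trimethoxybenzyl)pent-4-enoate (racemic) | COC(=O)C(CC=C)Cc1cc(OC)c(OC)c(OC)c1 | intermediate
5 | methyl 4-oxo-2-(3,4,5-trimethoxybenzyl)butanoate (racemic) | COC(=O)C(CC=O)Cc1cc(OC)c(OC)c(OC)c1 | intermediate
6 | 3,4,5-trimethoxybenzyl chloride | COc1cc(CCl)cc(OC)c1OC | starting material
7 | methyl (E)-4-(pyrrolidin-1-yl)-2-(3,4,5-trimethoxybenzyl)but-3-enoate (racemic, not isolated) | COC(=O)C(/C=C/N1CCCC1)Cc1cc(OC)c(OC)c(OC)c1 | intermediate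
8 | 1-[4-methoxy-4-oxo-2,3-bis(3,4,5-trimethoxybenzyl)butylidene]pyrrolidin-1-ium chloride (stereoisomer mixture, not isolated) | COC(=O)C(Cc1cc(OC)c(OC)c(OC)c1)C(C=[N+]1CCCC1)Cc1cc(OC)c(OC)c(OC)c1.[Cl-] | intermediate
9 | methyl 4-oxo-2,3-bis(3,4,5-trimethoxybenzyl)butanoate (all four stereoisomers, both centres undefined) | COC(=O)C(Cc1cc(OC)c(OC)c(OC)c1)C(C=O)Cc1cc(OC)c(OC)c(OC)c1 | intermediate
10 | methyl (3R)-4-hydroxy-2,3-bis(3,4,5-trimethoxybenzyl)butanoate (C2 epimers, not isolated) | COC(=O)C(Cc1cc(OC)c(OC)c(OC)c1)[C@H](CO)Cc1cc(OC)c(OC)c(OC)c1 | intermediate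
11 | (4R)-3,4-bis(3,4,5-trimethoxybenzyl)oxolan-2-one (C3 epimers) | COc1cc(C[C@H]2COC(=O)C2Cc2cc(OC)c(OC)c(OC)c2)cc(OC)c1OC | intermediate
12 | (3R,4R)-3,4-bis(3,4,5-trimethoxybenzyl)oxolan-2-one, (-)-cubebininolide | COc1cc(C[C@H]2COC(=O)[C@@H]2Cc2cc(OC)c(OC)c(OC)c2)cc(OC)c1OC | target

Total step count: 6. Longest linear sequence: 6 steps (from 1 to 12).

**Steps most likely to fail**

1. Step 5. What may go wrong:
 - The catalyst may discriminate the C4 epimers too weakly when the neighbouring C3 centre is of the mismatched configuration.
 - Enolisation of an aldehyde with two alkyl branches may be slower than its reduction.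
 - The aldehyde may be lost to base-induced aldol or Tishchenko pathways.

 The fallback uses known auxiliary chemistry; it sets out from 1 and 6 and comes back at 12.
 - Acid 1 is converted with pivaloyl chloride and Et3N into 3-(3,4,5-trimethoxyphenyl)propanoic pivalic anhydride F1.
 - F1 acylates (S)-4-benzyloxazolidin-2-one (LiCl, Et3N, THF) to give (4S)-4-benzyl-3-[3-(3,4,5-trimethoxyphenyl)propanoyl]oxazolidin-2-one F2.
 - The sodium (Z)-enolate of F2 (NaN(SiMe3)2, THF, -78 °C) is alkylated with tert-butyl bromoacetate on the face away from the auxiliary benzyl group, which should give tert-butyl (3R)-4-[(4S)-4-benzyl-2-oxooxazolidin-3-yl]-4-oxo-3-(3,4,5-trimethoxybenzyl)butanoate F3.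
 - LiBH4 (THF, MeOH, 0 °C) removes the auxiliary reductively to give tert-butyl (3R)-4-hydroxy-3-(3,4,5-trimethoxybenzyl)butanoate F4.
 - CF3CO2H in CH2Cl2 closes F4 to (4R)-4-(3,4,5-trimethoxybenzyl)oxolan-2-one F5.
 - The lithium enolate of F5 (LiN(SiMe3)2, THF/DMPU, -78 to 0 °C) is benzylated with 6 anti to the C4 substituent, which sets C3 trans under kinetic control and gives 12 directly.

2. Step 4. What may go wrong: alkylation of the enamine at nitrogen, a second benzylation at the same carbon, and self-condensation of the aldehyde while the enamine forms. The fallback sets out from 5 and comes back at 9.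
 - Amine-catalysed aldol condensation of 5 with 3,4,5-trimethoxybenzaldehyde (pyrrolidine and PhCO2H as catalysts, toluene, 4 Å molecular sieves, 60 °C) should give methyl (3E)-3-formyl-4-(3,4,5-trimethoxyphenyl)-2-(3,4,5-trimethoxybenzyl)but-3-enoate F6.
 - The C=C bond of F6 alone is then saturated with H2 (1 atm) over Pd/C (palladium on carbon) in EtOAc at 25 °C, stopped after one equivalent, the way 2-alkylcinnamaldehydes are turned into 2-alkyl-3-arylpropanals. This gives 9 as the same unselective stereoisomer mixture.

3. Step 6. What may go wrong: the equilibration may stop short of full conversion, because the cis lactone keeps a finite share at equilibrium and DBU may enolise the lactone only slowly. The fallback sets out from 11 and comes back at 12.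
 - Equilibration is run at 25 °C with NaOMe in MeOH, where the trans preference is larger; any ring-opened 10 is reclosed with TsOH.
 - 12 is then separated on silica from the cis lactone (3S,4R)-3,4-bis(3,4,5-trimethoxybenzyl)oxolan-2-one F7, which is returned to the base treatment.
 - The approach thus changes from a single thermodynamic pass to a separate-and-recycle loop.

**Further compounds**
F1 | step 5 | 3-(3,4,5-trimethoxyphenyl)propanoic pivalic anhydride | COc1cc(CCC(=O)OC(=O)C(C)(C)C)cc(OC)c1OC
F2 | step 5 | (4S)-4-benzyl-3-[3-(3,4,5-trimethoxyphenyl)propanoyl]oxazolidin-2-one | COc1cc(CCC(=O)N2[C@@H](Cc3ccccc3)COC2=O)cc(OC)c1OC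
F3 | step 5 | tert-butyl (3R)-4-[(4S)-4-benzyl-2-oxooxazolidin-3-yl]-4-oxo-3-(3,4,5-trimethoxybenzyl)butanoate | COc1cc(C[C@H](CC(=O)OC(C)(C)C)C(=O)N2[C@@H](Cc3ccccc3)COC2=O)cc(OC)c1OC
F4 | step 5 | tert-butyl (3R)-4-hydroxy-3-(3,4,5-trimethoxybenzyl)butanoate | COc1cc(C[C@H](CC(=O)OC(C)(C)C)CO)cc(OC)c1OC
F5 | step 5 | (4R)-4-(3,4,5-trimethoxybenzyl)oxolan-2-one | COc1cc(C[C@H]2COC(=O)C2)cc(OC)c1OC
F6 | step 4 | methyl (3E)-3-formyl-4-(3,4,5-trimethoxyphenyl)-2-(3,4,5-trimethoxybenzyl)but-3-enoate | COC(=O)C(Cc1cc(OC)c(OC)c(OC)c1)/C(C=O)=C\c1cc(OC)c(OC)c(OC)c1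
F7 | step 6 | (3S,4R)-3,4-bis(3,4,5-trimethoxybenzyl)oxolan-2-one (cis lactone) | COc1cc(C[C@H]2COC(=O)[C@H]2Cc2cc(OC)c(OC)c(OC)c2)cc(OC)c1OC
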